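The readings are simulated with made-up constants; the scatter is artificial.

The trap in these flasks, where nucleophile and electrophile give target, is to read progress off the target.

in all of them: electrophile 0.065 M

| run | nucleophile | remark | time |
|---|---|---|---|
| maple | 0.095 M | run made earlier |  |
| birch | 0.20 M | run made earlier |  |
| south-west | 0.130 M |  | 25 h |
| north | 0.260 M |  | 25 h |

| run | time / h | electrophile / % | target / % |
|---|---|---|---|
| maple | 1.33 | 99.5 | 2.1 |
| maple | 4.00 | 93.4 | 3.5 |
| maple | 8.00 | 91.5 | 6.5 |
| maple | 10.0 | 92.3 | 8.0 |
| maple | 15.0 | 87.9 | 13.4 |
| maple | 20.0 | 85.2 | 15.7 |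
| maple | 25.0 | 80.8 | 17.1 |
| birch | 4.00 | 94.0 | 7.8 |
| birch | 8.00 | 84.7 | 12.8 |
| birch | 10.0 | 81.1 | 14.8 |
| birch | 15.0 | 74.5 | 20.6 |
| birch | 20.0 | 72.0 | 24.3 |
| birch | 25.0 | 66.1 | 25.0 |

(each reading ± 1 percentage point)

1. part of the electrophile that has reacted at the end, south-west
2. part of the electrophile that has reacted at the end, north
3. what raising the concentration of nucleophile from its lowest to its highest value here does to the part of the electrophile that has reacted (changes below 5 percentage points count as none) (no change / it rises / it falls)



At the end of birch, after 25.0 h, the electrophile has lost 33.9% of its charge while target reads 25.0%. That gap of 8.9 percentage points compares with 2.1 points in maple. The question counts electrophile gone, so the electrophile readings are the ones to use, whatever carries the gap.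

Take the nucleophile at its charge, as in a pseudo-first-order reckoning, and divide the logarithm of the electrophile's fall by c_nucleophile and by time:

κ(maple) = 0.0898 M⁻¹ h⁻¹
κ(birch) = 0.0828 M⁻¹ h⁻¹

Birch has twice the nucleophile of maple, yet these readings differ by just 0.00700 M⁻¹ h⁻¹. Their mean, a value read from scattered readings, is the exposure constant κ = 0.0863 M⁻¹ h⁻¹.

This reckoning then gives a ladder of electrophile half-lives, ln(2)/(κ c_nucleophile), fastest first:

north: 30.9 h
birch: 40.2 h
south-west: 61.8 h
maple: 84.6 h

The asked 25 h lies below the lowest rung, so electrophile should still be the larger part in both new flasks: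

south-west: 1 − exp(−κ c_nucleophile t) = 24.5%
north: 42.9%

The forecast, made from the same runs, says 24% for south-west, 40% for north, and it rises. Its north value lies below this reckoning, on its own ground: “This hints at reversibility, side chemistry or saturation, so I shade this slightly lower”.

    nucleophile + target → over-reaction product (k = 0.00233 M⁻¹ min⁻¹)
    electrophile + nucleophile → acid set free + target (k = 0.00167 M⁻¹ min⁻¹)
    nucleophile + acid set free ⇌ protonated nucleophile, settled at all times (K = 14000 M⁻¹)

South-west gives 24.4% and north 43.0%: it rises, by 19 points, and the forecast held. North holds 14.3% of over-reaction product at 25.0 h, yet the step that makes it shifts north's answer by less than the margin. With κ, north should keep 57.1% of its electrophile, and it keeps 57.0%. A neighbour flask, like south-west but with 0.52 M of nucleophile, has an exposure κ c_nucleophile t of 1.12, which reckons to 67.4% reacted; that flask gave 68.0%.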